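Read the tails.

| flask | D | X | remark | time | volume of the second phase over the first |
|---|---|---|---|---|---|
| ochre | 11 mM | 3.5 equiv | run made earlier |  |  |
| green | 11 mM | 5.5 equiv | run made earlier |  |  |
| blue | 22 mM | 2.5 equiv | run made earlier |  |  |
| flask | 11 mM | 2.50 equiv |  | 40 h | 0.50 |

- in the second phase: X; everything else is in the first
- charges count per volume of the first phase; a concentration in a rate is the amount of a species over the volume of its own phase; every rate counts per litre of the first phase
- the earlier runs hold the two phases in the same ratio of volumes as the flask asked about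
- what has gone from D into another species counts as reacted, even if it can come back

- amount of L at 40 h, in percent of the D charged
- part of the D charged that has reacted at 40 h

| run | time / h | L / % | D / % |
|---|---|---|---|
| ochre | 2.50 | 5.1 | 83.5 |
| ochre | 4.00 | 7.8 | 74.9 |
| ochre | 6.00 | 11.1 | 67.3 |
| ochre | 10.0 | 15.1 | 54.9 |
| ochre | 15.0 | 17.0 | 45.9 |
| ochre | 20.0 | 18.9 | 40.2 |
| ochre | 30.0 | 19.1 | 34.3 |
| green | 2.50 | 8.2 | 80.9 |
| green | 4.00 | 12.3 | 70.0 |
| green | 6.00 | 16.3 | 60.8 |
| green | 10.0 | 21.0 | 47.9 |
| green | 15.0 | 23.1 | 38.0 |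
| green | 20.0 | 24.1 | 32.4 |
| green | 30.0 | 22.2 | 25.2 |
| blue | 6.00 | 14.7 | 63.0 |
| blue | 12.0 | 19.9 | 45.8 |
| blue | 20.0 | 21.5 | 35.2 |
| blue | 25.0 | 21.4 | 31.7 |
| blue | 30.0 | 20.5 | 28.4 |

(standard deviation of a reading: 0.5 percentage points)

In each run D falls fast and then slowly, so the late rows carry the argument. Between 20.0 h and 30.0 h ochre D goes from 40.2% to 34.3%, a rate constant of 0.0159 h⁻¹; the green row gives 0.0251 h⁻¹. Charged c_X is 38.5 mM in ochre and 60.5 mM in green, and the mean constant per charged c_X, multiplied by the 27.5 mM charged in the flask, gives 0.0114 h⁻¹. The tail therefore reads as pseudo-first-order in D. Run back to zero time, these two tails start from about 54.4% of the D charged.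

For the flask, ln(2) over that constant gives 60.9 h, the tail half-life. My reckoning then leaves D at 34.5% after 40 h, so 65.5% has reacted; it says nothing about L.

The forecast gives L 14% (12.3% to 15.8%) and reacted D 65% (61.5% to 68.5%), reading that the “slowing D tail suggests the side route is reversible”.

The flask gives L 16.1%, above the forecast's range, and reacted D 63.8%, inside its range.

    Q ⇌ X, rate k1*([Q] - [X]/K1) per volume of the first phase (partition coefficient = 2.90, kL = 0.0410 min⁻¹)
    D + Q → L (k = 0.0300 M⁻¹ min⁻¹)
    Q + L → G (k = 0.0220 M⁻¹ min⁻¹)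
    D ⇌ J (K = 0.640, k = 9.10 × 10⁻⁴ min⁻¹)
    L → E (k = 4.70 × 10⁻⁴ min⁻¹)

The step between D and J has a relaxation half-life of 4.95 h, shorter than 40 h. In the flask, D and J together fall from 76.2% at 20.0 h to 62.2% at 40.0 h, a half-life of 68.2 h, against the 60.9 h reckoned from the tails. X at 1.87 equiv or 3.23 equiv moves the flask's reacted D by 5 points. For the neighbour with 6.6 mM of D, at the same equivalents of X, the same reckoning stretches the half-life to 102 h and leaves 58.5% reacted; that neighbour gives 56.1%.

(The readings are simulated on assumed constants; noise was put on by code.)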